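**Plan**

1. The target is (3R,6R,3'R,6'R)-ε,ε-carotene-3,3'-diol, C2-symmetric. Ring atoms carry carotenoid numbers: C1 = CMe2, C2 = CH2, C3 = CHOH, C4H=C5(Me), C6 = ring CH bearing chain carbon C7.
2. Retrosynthesis: cut C11=C12 and C11'=C12' (twofold Wittig, two C15 phosphonium salts plus a C10 dialdehyde), then C9–C10 (vinyl Grignard), then C7=C8 (Wittig), then the ring bonds C3–C4 and C1–C6.
3. Enabling feature: each ring with its C7 consists of two 3-methylbut-2-enoyl C5 units, C16/C17–C1–C2–C3 and C4–C5(C18)–C6–C7. Joining the γ-carbon C4 of one unit to the acyl carbon C3 of the other, and its α-carbon C6 to the β-carbon C1, gives the 3-oxo ring with C4=C5 already in the ε position.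
4. Forward: one-flask cyclodimerization of 3-methylbut-2-enoyl chloride gives the racemic 3-oxo ester (acid chloride, pyranone ring and ketone level are the helpers). Then ketone to alcohol, ester to aldehyde, enone, vinyl carbinol, C15 salt; both ends are joined to the C10 unit last.
5. Stereochemistry: C6 of the keto ester is labile (vinylogous β-keto ester), so one asymmetric transfer hydrogenation with dynamic kinetic resolution should set C3 (catalyst) and C6 (matched substrate bias, trans). All chain double bonds are E from stabilized-ylide or thermally equilibrated Wittig steps.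

Key step: step 1

Remark on the chemistry: the free C3 hydroxyl is carried unprotected from step 2 on; one extra equivalent of iBu2AlH or Grignard reagent is spent on it.

**Step 1**
Reactants: 1 3-methylbut-2-enoyl chloride (two molecules)
Product: 5 methyl 2,6,6-trimethyl-4-oxocyclohex-2-ene-1-carboxylate (racemic), via isopropenylketene 2 (not isolated), via pyranone dimer 3 (not isolated), via open-chain sodium enolate 4 (not isolated)
Conditions: Et3N (1.1 equiv), toluene, 0 °C to rt; Et3N·HCl filtered off; then NaOMe (1.2 equiv per dimer), MeOH, 65 °C; AcOH quench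
Reagents that add atoms: sodium methoxide, C[O-].[Na+]
Why: Proposed new method: Et3N dehydrochlorinates 1 to isopropenylketene 2, which is C-acylated at its γ-carbon by a second molecule of 1, so the C3–C4 bond forms first and the resulting δ-oxo dienyl ketene closes on oxygen (oxa-6π) to the temporary pyranone ring of 3. Methoxide opens the lactone at its acyl carbon to enolate 4, a 3-oxido-1,3,5-hexatriene spanning C1=C2–C3(O–)=C4–C5=C6 that is stabilized by both carbonyls and whose geometry equilibrates by proton exchange in methanol. Thermal disrotatory 6π electrocyclization of 4 (equivalently a 6-endo-trig Michael addition of the ester α-carbon C6 to the Me2C= terminus C1) closes the carbocycle, and proton transfer gives the extended enolate of 5 as the thermodynamic sink until the acetic acid quench. The closest known reactions are the amine-induced self-condensation of α,β-unsaturated acid chlorides through vinylketenes to 2-pyranones, the alkoxide ring opening of 2-pyranones and the base-induced ring closure of phorone to isophorone. γ- over α-acylation is secured by the vinylketene manifold, in which γ-acylation is funnelled on by pyranone closure; C- over O-cyclization is secured by holding 4 as its enolate in methanol, where the ester cannot acylate and only C–C closure is irreversible; the C4=C5 position follows from the enone that the closure leaves. The one new stereocentre, C6, is α to the ester and γ to the enone, so it forms racemic and stays labile, which step 2 uses.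

**Step 2**
Reactants: 5 methyl 2,6,6-trimethyl-4-oxocyclohex-2-ene-1-carboxylate (racemic)
Product: 6 methyl (1R,4R)-4-hydroxy-2,6,6-trimethylcyclohex-2-ene-1-carboxylate
Conditions: RuCl[(R,R)-TsDPEN](p-cymene) (1 mol %), HCO2H/Et3N (1:2), DBU (0.2 equiv), DMF, 40 °C
Reagents that add atoms: none
Why: Proposed new method: asymmetric transfer hydrogenation run as a dynamic kinetic resolution, the closest known reaction being the DKR of α-substituted β-keto esters with the same Ru/TsDPEN catalysts; here the labile centre is one vinylogous position further away (C6–H is α to the ester and γ to the enone), so the amine base should racemize 5 through its extended enolate while the Ru–H/N–H pair reduces only the C=O (outer-sphere 1,2-delivery, the C4=C5 π-bond taking the place of the aryl group of acetophenone-type substrates), which with the (R,R)-ligand should set C3 as R. The (6R)-enantiomer should react faster because the hydride then enters anti to the pseudoaxial C1 methyl of the half-chair that carries the ester pseudoaxial (matched case), giving the 3,6-trans alcohol 6, whose C6–H is no longer acidic enough to epimerize.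

**Step 3**
Reactants: 6 methyl (1R,4R)-4-hydroxy-2,6,6-trimethylcyclohex-2-ene-1-carboxylate
Product: 7 (1R,4R)-4-hydroxy-2,6,6-trimethylcyclohex-2-ene-1-carbaldehyde
Conditions: iBu2AlH (2.3 equiv), CH2Cl2, −78 °C; MeOH, then aq. potassium sodium tartrate
Reagents that add atoms: none
Why: Partial reduction of an ester by iBu2AlH: the first equivalent converts the hydroxyl into its aluminium alkoxide, the second adds once to the hindered ester to give a tetrahedral aluminate that is stable at −78 °C and releases the aldehyde only on neutral work-up, so the α-stereocentre C6 and the unconjugated C4=C5 bond are kept.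

**Step 4**
Reactants: 7 (1R,4R)-4-hydroxy-2,6,6-trimethylcyclohex-2-ene-1-carbaldehyde
Product: 8 (3E)-4-[(1R,4R)-4-hydroxy-2,6,6-trimethylcyclohex-2-en-1-yl]but-3-en-2-one
Conditions: Ph3P=CHC(O)CH3 (1.5 equiv), toluene, 90 °C
Reagents that add atoms: 1-(triphenylphosphoranylidene)propan-2-one, CC(=O)C=P(c1ccccc1)(c1ccccc1)c1ccccc1
Why: Wittig reaction with a stabilized, practically non-basic ylide should give the E-enone without enolizing the β,γ-unsaturated aldehyde, so C6 is not epimerized and the ring double bond does not move into conjugation.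

**Step 5**
Reactants: 8 (3E)-4-[(1R,4R)-4-hydroxy-2,6,6-trimethylcyclohex-2-en-1-yl]but-3-en-2-one
Product: 9 (1E)-1-[(1R,4R)-4-hydroxy-2,6,6-trimethylcyclohex-2-en-1-yl]-3-methylpenta-1,4-dien-3-ol (both epimers at the new carbinol carbon)
Conditions: CH2=CHMgBr (2.5 equiv), THF, −20 to 0 °C; H2O quench
Reagents that add atoms: vinylmagnesium bromide, C=C[Mg]Br
Why: 1,2-Addition of a vinyl Grignard reagent to the enone carbonyl (the usual ionone to vinyl-carbinol conversion); one equivalent is consumed by the hydroxyl, and the new tertiary carbinol centre needs no control because it is destroyed in step 6.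

**Step 6**
Reactants: 9 (1E)-1-[(1R,4R)-4-hydroxy-2,6,6-trimethylcyclohex-2-en-1-yl]-3-methylpenta-1,4-dien-3-ol
Product: 10 [(2E,4E)-5-[(1R,4R)-4-hydroxy-2,6,6-trimethylcyclohex-2-en-1-yl]-3-methylpenta-2,4-dien-1-yl]triphenylphosphonium bromide
Conditions: Ph3P·HBr (1.05 equiv), MeOH/CH2Cl2, 0 °C to rt; crystallization
Reagents that add atoms: triphenylphosphine hydrobromide, [Br-].[PH+](c1ccccc1)(c1ccccc1)c1ccccc1
Why: Acid-mediated allylic transposition (SN1'): the tertiary, doubly allylic carbinol ionizes to a pentadienyl cation that triphenylphosphine captures at the unhindered primary terminus to give the 9E salt, while the secondary C3 hydroxyl should ionize much more slowly under this weakly acidic reagent.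

**Step 7**
Reactants: 10 [(2E,4E)-5-[(1R,4R)-4-hydroxy-2,6,6-trimethylcyclohex-2-en-1-yl]-3-methylpenta-2,4-dien-1-yl]triphenylphosphonium bromide (2.2 equiv); 11 (2E,4E,6E)-2,7-dimethylocta-2,4,6-trienedial
Product: 14 (3R,6R,3'R,6'R)-ε,ε-carotene-3,3'-diol, via C15 ylide 12 (not isolated), via C25 hydroxy apo-aldehyde 13 (not isolated)
Conditions: NaOMe (2.4 equiv), MeOH/CH2Cl2, 0 °C to rt; then EtOH, reflux (Z to E isomerization); crystallization
Reagents that add atoms: none
Why: Twofold Wittig olefination of the dialdehyde with the semi-stabilized C15 ylide forms C11=C12 and C11'=C12'; the strained 11Z isomers formed alongside should isomerize thermally to the all-E polyene, and neither the hydroxyls nor the C3/C6 stereocentres are affected by methoxide at room temperature.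

**Compound list**

1 | 3-methylbut-2-enoyl chloride | CC(C)=CC(Cl)=O | starting material
2 | 3-methylbuta-1,3-dien-1-one (isopropenylketene) | C=C(C)C=C=O | intermediate
3 | 4-methyl-6-(2-methylprop-1-en-1-yl)-2H-pyran-2-one | CC(C)=CC1=CC(C)=CC(=O)O1 | intermediate
4 | sodium (2Z,4Z)-1-methoxy-3,7-dimethyl-1-oxoocta-2,4,6-trien-5-olate (geometry as first formed) | COC(=O)/C=C(C)\C=C(/[O-])C=C(C)C.[Na+] | intermediate
5 | methyl 2,6,6-trimethyl-4-oxocyclohex-2-ene-1-carboxylate (racemic) | COC(=O)C1C(C)=CC(=O)CC1(C)C | intermediate
6 | methyl (1R,4R)-4-hydroxy-2,6,6-trimethylcyclohex-2-ene-1-carboxylate | CC1=C[C@H](O)CC(C)(C)[C@H]1C(=O)OC | intermediate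
7 | (1R,4R)-4-hydroxy-2,6,6-trimethylcyclohex-2-ene-1-carbaldehyde | CC1=C[C@H](O)CC(C)(C)[C@H]1C=O | intermediate
8 | (3E)-4-[(1R,4R)-4-hydroxy-2,6,6-trimethylcyclohex-2-en-1-yl]but-3-en-2-one | CC1=C[C@H](O)CC(C)(C)[C@H]1/C=C/C(C)=O | intermediate
9 | (1E)-1-[(1R,4R)-4-hydroxy-2,6,6-trimethylcyclohex-2-en-1-yl]-3-methylpenta-1,4-dien-3-ol | CC1=C[C@H](O)CC(C)(C)[C@H]1/C=C/C(C)(O)C=C | intermediate
10 | [(2E,4E)-5-[(1R,4R)-4-hydroxy-2,6,6-trimethylcyclohex-2-en-1-yl]-3-methylpenta-2,4-dien-1-yl]triphenylphosphonium bromide | CC1=C[C@H](O)CC(C)(C)[C@H]1/C=C/C(C)=C/C[P+](c1ccccc1)(c1ccccc1)c1ccccc1.[Br-] | intermediate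
11 | (2E,4E,6E)-2,7-dimethylocta-2,4,6-trienedial | O=C/C(C)=C/C=C/C=C(C)/C=O | starting material
12 | (1R,4R)-3,5,5-trimethyl-4-[(1E,3E)-3-methyl-5-(triphenylphosphoranylidene)penta-1,3-dien-1-yl]cyclohex-2-en-1-ol (C15 ylide) | CC1=C[C@H](O)CC(C)(C)[C@H]1/C=C/C(C)=C/C=P(c1ccccc1)(c1ccccc1)c1ccccc1 | intermediate
13 | (2E,4E,6E,8E,10E,12E)-13-[(1R,4R)-4-hydroxy-2,6,6-trimethylcyclohex-2-en-1-yl]-2,7,11-trimethyltrideca-2,4,6,8,10,12-hexaenal | CC1=C[C@H](O)CC(C)(C)[C@H]1/C=C/C(C)=C/C=C/C(C)=C/C=C/C=C(C)/C=O | intermediate
14 | (3R,6R,3'R,6'R)-ε,ε-carotene-3,3'-diol | CC1=C[C@H](O)CC(C)(C)[C@H]1/C=C/C(C)=C/C=C/C(C)=C/C=C/C=C(C)/C=C/C=C(C)/C=C/[C@H]1C(C)=C[C@H](O)CC1(C)C | target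

**Step count and risks**

Total step count: 7. Longest linear sequence: 7 steps (1 to 5, 6, 7, 8, 9, 10, 14); 11 is purchased.

Steps most likely to fail:

- **Step 1.** The open-chain enolate may fail to close at the hindered Me2C= terminus and revert to the pyranone on work-up, it may be cleaved by methoxide in a retro-Claisen sense, or the first stage may acylate at the α-carbon or oligomerize. The fallback uses known chemistry, sets out from 1 and comes back at 5. Compound 1 is treated with Me2CuLi (THF, −78 °C) to give 4-methylpent-3-en-2-one F1 (also a bulk chemical). F1 is then condensed with methyl acetoacetate (ZnCl2, toluene, reflux with water removal): Michael addition of the acetoacetate α-carbon to the Me2C= terminus, then aldol condensation of the methyl ketone onto the acetoacetate carbonyl, gives 5. The ring is then made through C1–C6 and C4=C5.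

- **Step 2.** The two enantiomers of 5 may be reduced at similar rates (poor diastereoselection), racemization at the hindered C6–H may be slower than reduction, or conjugate reduction may compete. The fallback uses known chemistry, sets out from 5 and comes back at 6. Corey–Bakshi–Shibata reduction ((S)-2-methyl-CBS-oxazaborolidine 10 mol %, BH3·SMe2, THF, −20 °C) sets C3 as R under reagent control in both enantiomers of 5. The (6R)-ketone gives 6, and the (6S)-ketone gives the cis diastereomer methyl (1S,4R)-4-hydroxy-2,6,6-trimethylcyclohex-2-ene-1-carboxylate F2, which is removed by chromatography. Stereocontrol then rests on reagent control plus diastereomer separation instead of dynamic resolution.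

- **Step 6.** The allylic C3 hydroxyl may ionize under the acid (epimerization at C3 or dehydration), or the pentadienyl cation may lose a proton toward retro-type dienes. The fallback sets out from 8 and comes back at 14, with the polarity of the final olefination reversed and no acid used. Horner–Wadsworth–Emmons reaction of 8 with diethyl (cyanomethyl)phosphonate (NaH 2.2 equiv, THF, 0 °C to rt) gives (2E,4E)-5-[(1R,4R)-4-hydroxy-2,6,6-trimethylcyclohex-2-en-1-yl]-3-methylpenta-2,4-dienenitrile F3 (2E isomer separated). iBu2AlH (CH2Cl2, −78 °C; wet silica gel work-up) reduces it to (2E,4E)-5-[(1R,4R)-4-hydroxy-2,6,6-trimethylcyclohex-2-en-1-yl]-3-methylpenta-2,4-dienal F4. Twofold Wittig reaction of F4 with [(2E,4E,6E)-2,7-dimethylocta-2,4,6-triene-1,8-diyl]bis(triphenylphosphonium) dibromide (NaOMe, MeOH/CH2Cl2; then EtOH, reflux) gives 14.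

**Further compounds**

F1 | step 1 | 4-methylpent-3-en-2-one | CC(C)=CC(C)=O
F2 | step 2 | methyl (1S,4R)-4-hydroxy-2,6,6-trimethylcyclohex-2-ene-1-carboxylate | CC1=C[C@H](O)CC(C)(C)[C@@H]1C(=O)OC
F3 | step 6 | (2E,4E)-5-[(1R,4R)-4-hydroxy-2,6,6-trimethylcyclohex-2-en-1-yl]-3-methylpenta-2,4-dienenitrile | CC1=C[C@H](O)CC(C)(C)[C@H]1/C=C/C(C)=C/C#N
F4 | step 6 | (2E,4E)-5-[(1R,4R)-4-hydroxy-2,6,6-trimethylcyclohex-2-en-1-yl]-3-methylpenta-2,4-dienal | CC1=C[C@H](O)CC(C)(C)[C@H]1/C=C/C(C)=C/C=O
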